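## The problem

The target is an achiral bibenzyl. Ring A is pentasubstituted (C1 OMe, C2 H, C3 OH, C4 and C6 each a 4-hydroxybenzyl group, C5 the CH2CH2 bridge). The bridge leads to a 1,2,4-trisubstituted ring B, which carries a third 4-hydroxybenzyl group ortho to the bridge and a hydroxyl para to that benzyl group. There is no stereocentre and no stereogenic double bond, so nothing has to be controlled or relayed; any sp3 centre formed on the way may be a mixture as long as it is erased later. The difficulty is constitutional: ring A has five contiguous substituents, C5 sits between two arylmethyl groups, and the two oxygens differ only by one methyl group. Four of the five phenolic oxygens must be masked and freed again without touching the C1 methyl ether. All rings are electron-rich, and the three Ar–CH2–Ar methylene groups lose hydride easily to strong oxidants, above all the one in the ring B arm, which is para to oxygen on both sides. The enabling feature is the local symmetry of ring A: apart from the O-methyl group it is symmetric about the axis through C2–H and C5, so a 4,6-dibenzyl-5-alkylcyclohexane-1,3-dione has only one mono methyl enol ether and can give only one 3-methoxyphenol. C4, C5 and C6 with their substituents then map onto the α- and β-carbons of an enone and the central carbon of a benzylmalonate.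

## Retrosynthesis

**Protecting groups (22 to 21).** Four O–CH2Ph bonds are cut. Benzyl ethers withstand methoxide, hot chloride in DMSO, acid catalysis and lithium amide, and are removed by neutral hydrogenolysis that leaves the methyl ether and the diarylmethanes alone. Silyl ethers would not survive methoxide, and methyl ethers could not be told from the C1 methoxy group. The forward step only has to be a clean hydrogenolysis of tetra-benzyl ether 21 to target 22.

**Ring A aromaticity (21 to 18 to 17).** No carbon–carbon bond is cut; one unsaturation is removed, so ring A becomes 3-methoxycyclohexenone 18, the only mono methyl enol ether of the constitutionally symmetric dione 17. This moves all regiochemistry of ring A into sp3 chemistry. A quinone dehydrogenation of neutral 18 needs heat and would compete with hydride abstraction from the bis(4-alkoxyphenyl)methane unit. Enone 18 is therefore first converted into silyl dienol ether 19, which one equivalent of DDQ should oxidize at low temperature to aryl silyl ether 20; hydrolysis gives phenol 21. The forward step must distinguish a siloxydiene from a diarylmethane.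

**Ester removal (17 to 16).** The C1–CO2Me bond is restored. The ester is needed in 16 as the acidifying group of the donor and as the partner of the second ester in ring closure. Its removal from the quaternary carbon is asked of a dealkoxycarbonylation that does not depend on access to the hindered acyl carbon.

**Ring A skeleton (16 to 12 and 14).** Two ring bonds are cut: C1–C6 (quaternary carbon to bridge-bearing carbon) and C2–C3 (ester-derived carbonyl to ring CH2). This Michael–Claisen cut leads to acyclic enone 12 and benzylmalonate 14, each already carrying one arylmethyl group at the correct carbon, with ring B complete inside 12. The neighbouring options are weaker: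
- Benzylating a preformed resorcinol twice would need control of ortho/para selectivity and differentiation of the oxygens.
- An unsubstituted malonate would require a later regioselective C-benzylation.
- An acetoacetate-type donor would give a ring with only one oxygen.

The forward reaction must add a tertiary carbanion to a trisubstituted enone and then close the ring.

**Malonate 14 (to 13 and 5).** One C–C bond is cut by malonic ester alkylation of dimethyl malonate 13 with benzylic chloride 5.

**Enone 12 (to 11 and 9).** The C3=C4 double bond is cut as a Horner–Wadsworth–Emmons olefination of α-benzylated ketophosphonate 11 with aldehyde 9. The alternative, a cross-aldol condensation of a 4-arylbutan-2-one at its internal methylene with enolizable 9, leaves the site of enolization (methyl or methylene) and the self-condensation of 9 uncontrolled. The phosphonate fixes the position of the new double bond. Phosphonate 11 comes from commercial 10 and chloride 5.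

**Ring B aldehyde 9 (to 8, 7, 4, 2, 1).** Aldehyde 9 is the partial reduction product of ester 8, which is the conjugate reduction product of cinnamate 7. The aryl–CH2 bond of 7 is cut to aryl bromide 4 and benzylic zinc reagent 6, made from the same chloride 5 that serves 11 and 14. Bromide 4 is the olefination product of aldehyde 2 with phosphonate 3, and 2 is the benzyl ether of commercial 1, which already has the 1,2,4-pattern of ring B. Olefination comes before the coupling so that no aldehyde is exposed to the organozinc reagent.

## Roads not taken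

**Alternative 1:** The bridge is cut at both aryl–C bonds after raising it to an alkyne. Diarylalkyne A1 would come from ring A iodide A2, ethynyltrimethylsilane A3 and ring B bromide A4 by a one-pot double Sonogashira coupling, with the terminal alkyne unmasked between the two couplings.
- Merits: the route is convergent, both bonds form by well-understood palladium/copper catalysis, A4 is close to bromo aldehyde 1, and one hydrogenation would saturate the alkyne and remove all five benzyl groups.
- Weak points: A2 is a hexasubstituted benzene with its iodine between two arylmethyl groups. Making it requires two regioselective benzylations and a halogenation of a 5-substituted resorcinol plus a statistical monoalkylation to tell the oxygens apart, which is the ring A problem left unsolved. The di-ortho-substituted iodide would couple slowly, and a one-pot unsymmetrical sequence risks symmetrical diarylalkynes.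
- Comparison: in convergence and in its end game Alternative 1 is better. The chosen plan sets against it that every substituent of ring A is placed by the connectivity of acyclic precursors and that the methyl ether needs no selective step.

**Alternative 2:** Three bonds to ring A are cut at once: both aryl–CH2 bonds and the aryl–vinyl bond of stilbene A5. Iodoarene A6, two equivalents of benzylic chloride 5 and ring B styrene A7 would be joined by a Catellani-type palladium relay, in which a strained bicyclic alkene carries palladium from the ipso carbon to both ortho positions before a terminating Heck reaction.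
- Merits: no other plan matches its step economy, and the same global hydrogenation would finish the synthesis.
- Weak points: each ortho C–H to be benzylated lies between the iodine and an alkoxy group, so both alkylations must create a 1,2,3-trisubstituted array, which this relay tolerates poorly. Benzylic chlorides can also couple directly with palladium, four components must react in a fixed order, and A6 still needs a statistical monomethylation.
- Comparison: if it worked it would be clearly shorter. The chosen route is longer but uses reaction types known for each substrate class, and the risk of its key step is one of rate, not of selection among four components.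

**Alternative 3:** Two bonds of ring B are cut. Siloxy diene A10 (trans-1-methoxy-3-(trimethylsilyloxy)buta-1,3-diene, the Danishefsky diene) would add across the triple bond of ynone A9, and loss of methanol and the silyl group would aromatize the adduct to 4-aroylphenol A8.
- Merits: the polarization of both partners dictates the regiochemistry, so the 1,2,4-pattern of ring B and its hydroxyl arise without ambiguity.
- Weak points: ring B is the simple ring, and its pattern is already present in commercial 1. A9 must contain the complete hexasubstituted ring A with differentiated oxygens and a side chain, so every objection to A2 returns. The diaryl ketone of A8 must also be reduced to a methylene group.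
- Comparison: Alternative 3 is better only in the certainty of its cycloaddition, which the hindered annulation of the chosen plan cannot match. The chosen plan is better in spending its ring-forming step on ring A, where the substitution problem lies.

Key step: step 9

Assumption: the target has no stereocentre; intermediates with transient sp3 centres (11, 15 to 19 and the fallback compounds) are racemic or diastereomer mixtures, so their SMILES carry no configuration.

## Route

Step 1
Reactants: 1 2-bromo-5-hydroxybenzaldehyde
Product: 2 5-(benzyloxy)-2-bromobenzaldehyde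
Conditions: BnBr, K2CO3, DMF, rt
Reagents that add atoms: benzyl bromide, BrCc1ccccc1
Why: Williamson ether synthesis; the phenoxide is alkylated at oxygen and the aldehyde and aryl bromide are inert to carbonate.

Step 2
Reactants: 2 5-(benzyloxy)-2-bromobenzaldehyde; 3 trimethyl phosphonoacetate
Product: 4 methyl (E)-3-[5-(benzyloxy)-2-bromophenyl]prop-2-enoate
Conditions: NaH, THF, 0 °C → rt
Reagents that add atoms: none
Why: Horner–Wadsworth–Emmons olefination of a non-enolizable aryl aldehyde, which should give the E-enoate; it adds the two bridge carbons and removes the aldehyde before the organozinc step.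

Step 3
Reactants: 5 4-(benzyloxy)benzyl chloride; 4 methyl (E)-3-[5-(benzyloxy)-2-bromophenyl]prop-2-enoate
Product: 7 methyl (E)-3-{5-(benzyloxy)-2-[4-(benzyloxy)benzyl]phenyl}prop-2-enoate, via [4-(benzyloxy)benzyl]zinc chloride 6 (not isolated)
Conditions: Zn dust, LiCl, THF, rt; then 4, Pd(OAc)2 (2 mol %), SPhos (4 mol %), THF, rt → 50 °C
Reagents that add atoms: none
Why: LiCl-promoted zinc insertion into the benzylic chloride gives 6, which undergoes Negishi coupling with the aryl bromide at zerovalent palladium formed from Pd(OAc)2 and SPhos; benzylic zinc reagents tolerate esters and do not add to enoates without copper.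

Step 4
Reactants: 7 methyl (E)-3-{5-(benzyloxy)-2-[4-(benzyloxy)benzyl]phenyl}prop-2-enoate
Product: 8 methyl 3-{5-(benzyloxy)-2-[4-(benzyloxy)benzyl]phenyl}propanoate
Conditions: NaBH4, NiCl2·6H2O (20 mol %), MeOH/THF, 0 °C
Reagents that add atoms: none
Why: Nickel boride conjugate reduction of a cinnamate; it saturates the conjugated C=C and leaves the ester and the aryl benzyl ethers, which hydrogenation over palladium would cleave.

Step 5
Reactants: 8 methyl 3-{5-(benzyloxy)-2-[4-(benzyloxy)benzyl]phenyl}propanoate
Product: 9 3-{5-(benzyloxy)-2-[4-(benzyloxy)benzyl]phenyl}propanal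
Conditions: iBu2AlH (1.05 equiv), CH2Cl2, −78 °C; MeOH, then aq. potassium sodium tartrate
Reagents that add atoms: none
Why: Partial reduction of a methyl ester; the aluminium hemiacetal is stable at −78 °C and releases the aldehyde only on work-up.

Step 6
Reactants: 10 diethyl (2-oxopropyl)phosphonate; 5 4-(benzyloxy)benzyl chloride
Product: 11 diethyl {1-[4-(benzyloxy)phenyl]-3-oxobutan-2-yl}phosphonate (racemic)
Conditions: NaH, THF/DMF, 0 °C; 5, NaI (cat.), rt → 50 °C
Reagents that add atoms: none
Why: C-alkylation of the stabilized β-ketophosphonate anion at the carbon between phosphorus and carbonyl by SN2 displacement on the benzylic halide, with iodide catalysis; the new stereocentre is racemic and lost in step 7.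

Step 7
Reactants: 11 diethyl {1-[4-(benzyloxy)phenyl]-3-oxobutan-2-yl}phosphonate; 9 3-{5-(benzyloxy)-2-[4-(benzyloxy)benzyl]phenyl}propanal
Product: 12 (E)-3-[4-(benzyloxy)benzyl]-6-{5-(benzyloxy)-2-[4-(benzyloxy)benzyl]phenyl}hex-3-en-2-one
Conditions: Ba(OH)2·8H2O, THF/H2O (40:1), rt
Reagents that add atoms: none
Why: Horner–Wadsworth–Emmons olefination with an α-substituted β-ketophosphonate places the double bond regiospecifically at the benzyl-bearing carbon; the mild barium base should spare the enolizable aldehyde and favour the E-isomer (acetyl trans to the chain), although either geometry would serve in step 9.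

Step 8
Reactants: 13 dimethyl malonate; 5 4-(benzyloxy)benzyl chloride
Product: 14 dimethyl 2-[4-(benzyloxy)benzyl]malonate
Conditions: NaH, THF/DMF, 0 °C → rt (13 in twofold excess)
Reagents that add atoms: none
Why: Malonic ester alkylation with a reactive benzylic chloride; excess malonate suppresses dialkylation.

Step 9
Reactants: 12 (E)-3-[4-(benzyloxy)benzyl]-6-{5-(benzyloxy)-2-[4-(benzyloxy)benzyl]phenyl}hex-3-en-2-one; 14 dimethyl 2-[4-(benzyloxy)benzyl]malonate
Product: 16 methyl 1,5-bis[4-(benzyloxy)benzyl]-6-(2-{5-(benzyloxy)-2-[4-(benzyloxy)benzyl]phenyl}ethyl)-2,4-dioxocyclohexane-1-carboxylate (diastereomer mixture), via open-chain Michael adduct 15 (not isolated)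
Conditions: NaOMe (2 equiv), 14 (1.5 equiv), MeOH/THF, reflux; aq. HCl work-up
Reagents that add atoms: none
Why: Methoxide deprotonates 14 and the stabilized tertiary carbanion adds reversibly to the β-carbon of 12 (Michael addition) to give 15; proton exchange then delivers the methyl ketone enolate, which attacks one of the two ester groups and expels methoxide (Claisen, Dieckmann-type closure). The closest known reaction type is the dimedone-type Michael–Claisen annulation of malonates with enones that is used for 5-alkylcyclohexane-1,3-diones. The single ring closes in a 6-(enolexo)-exo-trig mode; the only other enolate of 15, at the benzyl-bearing α-carbon, could reach an ester only through a four-membered ring and is unproductive. Three sp3 stereocentres arise (C1, C5, C6) and none is controlled; C5 epimerizes under the conditions and all three disappear in steps 10 to 12. The selectivity needed is constitutional: 1,4- instead of 1,2-addition is secured by the soft, reversibly adding malonate, for which carbonyl addition is unproductive and reverts. The hindered addition is unfavourable and retro-Michael cleavage competes, but ring closure followed by deprotonation of the acidic 1,3-dione by the second equivalent of methoxide removes the product from all equilibria. Acidification at work-up should return 16 as a mixture of diastereomers and enol tautomers.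

Step 10
Reactants: 16 methyl 1,5-bis[4-(benzyloxy)benzyl]-6-(2-{5-(benzyloxy)-2-[4-(benzyloxy)benzyl]phenyl}ethyl)-2,4-dioxocyclohexane-1-carboxylate
Product: 17 4,6-bis[4-(benzyloxy)benzyl]-5-(2-{5-(benzyloxy)-2-[4-(benzyloxy)benzyl]phenyl}ethyl)cyclohexane-1,3-dione (diastereomer mixture)
Conditions: LiCl, H2O (2 equiv), DMSO, 150 °C
Reagents that add atoms: none
Why: Krapcho dealkoxycarbonylation; chloride attacks the O-methyl carbon by SN2, so the hindered quaternary acyl carbon need not be reached, and the resulting β-keto carboxylate loses CO2 and is protonated.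

Step 11
Reactants: 17 4,6-bis[4-(benzyloxy)benzyl]-5-(2-{5-(benzyloxy)-2-[4-(benzyloxy)benzyl]phenyl}ethyl)cyclohexane-1,3-dione
Product: 18 4,6-bis[4-(benzyloxy)benzyl]-5-(2-{5-(benzyloxy)-2-[4-(benzyloxy)benzyl]phenyl}ethyl)-3-methoxycyclohex-2-en-1-one (diastereomer mixture)
Conditions: HC(OMe)3, TsOH·H2O (cat.), MeOH, rt → 50 °C
Reagents that add atoms: methanol, CO; trimethyl orthoformate, COC(OC)OC
Why: Acid-catalysed O-methylation of a cyclic 1,3-dione (vinylogous Fischer esterification), with the orthoformate removing water; because the two carbonyl groups of 17 are constitutionally equivalent, only one enol ether constitution can form.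

Step 12
Reactants: 18 4,6-bis[4-(benzyloxy)benzyl]-5-(2-{5-(benzyloxy)-2-[4-(benzyloxy)benzyl]phenyl}ethyl)-3-methoxycyclohex-2-en-1-one
Product: 21 2,4-bis[4-(benzyloxy)benzyl]-3-(2-{5-(benzyloxy)-2-[4-(benzyloxy)benzyl]phenyl}ethyl)-5-methoxyphenol, via trimethylsilyl dienol ether 19 (not isolated), via aryl trimethylsilyl ether 20 (not isolated)
Conditions: LiN(iPr)2, THF, −78 °C; Me3SiCl, −78 → 0 °C; volatiles removed, pentane filtration; DDQ (1.05 equiv), 2,4,6-collidine, CH2Cl2, −40 → 0 °C; 1 M HCl, THF, rt
Reagents that add atoms: none
Why: Kinetic α′-deprotonation of the vinylogous ester and O-silylation give siloxydiene 19, and quinone dehydrogenation of a silyl dienol ether then removes hydride from C5 to give an arenium ion stabilized by both oxygens, which loses a proton to 20. The electron-rich diene should react with one equivalent of DDQ far below the temperature at which the diarylmethanes are attacked, and α′- or γ-enolization converge on the same arene because of the symmetry of ring A; dilute acid hydrolyses the aryl silyl ether.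

Step 13
Reactants: 21 2,4-bis[4-(benzyloxy)benzyl]-3-(2-{5-(benzyloxy)-2-[4-(benzyloxy)benzyl]phenyl}ethyl)-5-methoxyphenol
Product: 22 2,4-bis(4-hydroxybenzyl)-3-{2-[5-hydroxy-2-(4-hydroxybenzyl)phenyl]ethyl}-5-methoxyphenol (CNP0147493.0)
Conditions: H2 (1 atm), 10% Pd/C, EtOAc/MeOH, rt
Reagents that add atoms: none
Why: Hydrogenolysis of four aryl benzyl ethers under neutral conditions; the aryl methyl ether, the diarylmethane C–C bonds and the arenes are inert.

## Compound list

1 | 2-bromo-5-hydroxybenzaldehyde | O=Cc1cc(O)ccc1Br | starting material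
2 | 5-(benzyloxy)-2-bromobenzaldehyde | O=Cc1cc(OCc2ccccc2)ccc1Br | intermediate
3 | trimethyl phosphonoacetate | COC(=O)CP(=O)(OC)OC | starting material
4 | methyl (E)-3-[5-(benzyloxy)-2-bromophenyl]prop-2-enoate | COC(=O)/C=C/c1cc(OCc2ccccc2)ccc1Br | intermediate
5 | 4-(benzyloxy)benzyl chloride | ClCc1ccc(OCc2ccccc2)cc1 | starting material
6 | [4-(benzyloxy)benzyl]zinc chloride | Cl[Zn]Cc1ccc(OCc2ccccc2)cc1 | intermediate
7 | methyl (E)-3-{5-(benzyloxy)-2-[4-(benzyloxy)benzyl]phenyl}prop-2-enoate | COC(=O)/C=C/c1cc(OCc2ccccc2)ccc1Cc1ccc(OCc2ccccc2)cc1 | intermediate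
8 | methyl 3-{5-(benzyloxy)-2-[4-(benzyloxy)benzyl]phenyl}propanoate | COC(=O)CCc1cc(OCc2ccccc2)ccc1Cc1ccc(OCc2ccccc2)cc1 | intermediate
9 | 3-{5-(benzyloxy)-2-[4-(benzyloxy)benzyl]phenyl}propanal | O=CCCc1cc(OCc2ccccc2)ccc1Cc1ccc(OCc2ccccc2)cc1 | intermediate
10 | diethyl (2-oxopropyl)phosphonate | CCOP(=O)(CC(C)=O)OCC | starting material
11 | diethyl {1-[4-(benzyloxy)phenyl]-3-oxobutan-2-yl}phosphonate (racemic) | CCOP(=O)(OCC)C(Cc1ccc(OCc2ccccc2)cc1)C(C)=O | intermediate
12 | (E)-3-[4-(benzyloxy)benzyl]-6-{5-(benzyloxy)-2-[4-(benzyloxy)benzyl]phenyl}hex-3-en-2-one | CC(=O)/C(Cc1ccc(OCc2ccccc2)cc1)=C/CCc1cc(OCc2ccccc2)ccc1Cc1ccc(OCc2ccccc2)cc1 | intermediate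
13 | dimethyl malonate | COC(=O)CC(=O)OC | starting material
14 | dimethyl 2-[4-(benzyloxy)benzyl]malonate | COC(=O)C(Cc1ccc(OCc2ccccc2)cc1)C(=O)OC | intermediate
15 | dimethyl 2-[4-(benzyloxy)benzyl]-2-(4-[4-(benzyloxy)benzyl]-1-{5-(benzyloxy)-2-[4-(benzyloxy)benzyl]phenyl}-5-oxohexan-3-yl)malonate (diastereomer mixture) | COC(=O)C(Cc1ccc(OCc2ccccc2)cc1)(C(=O)OC)C(CCc1cc(OCc2ccccc2)ccc1Cc1ccc(OCc2ccccc2)cc1)C(Cc1ccc(OCc2ccccc2)cc1)C(C)=O | intermediate
16 | methyl 1,5-bis[4-(benzyloxy)benzyl]-6-(2-{5-(benzyloxy)-2-[4-(benzyloxy)benzyl]phenyl}ethyl)-2,4-dioxocyclohexane-1-carboxylate (diastereomer mixture) | COC(=O)C1(Cc2ccc(OCc3ccccc3)cc2)C(=O)CC(=O)C(Cc2ccc(OCc3ccccc3)cc2)C1CCc1cc(OCc2ccccc2)ccc1Cc1ccc(OCc2ccccc2)cc1 | intermediate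
17 | 4,6-bis[4-(benzyloxy)benzyl]-5-(2-{5-(benzyloxy)-2-[4-(benzyloxy)benzyl]phenyl}ethyl)cyclohexane-1,3-dione (diastereomer mixture) | O=C1CC(=O)C(Cc2ccc(OCc3ccccc3)cc2)C(CCc2cc(OCc3ccccc3)ccc2Cc2ccc(OCc3ccccc3)cc2)C1Cc1ccc(OCc2ccccc2)cc1 | intermediate
18 | 4,6-bis[4-(benzyloxy)benzyl]-5-(2-{5-(benzyloxy)-2-[4-(benzyloxy)benzyl]phenyl}ethyl)-3-methoxycyclohex-2-en-1-one (diastereomer mixture) | COC1=CC(=O)C(Cc2ccc(OCc3ccccc3)cc2)C(CCc2cc(OCc3ccccc3)ccc2Cc2ccc(OCc3ccccc3)cc2)C1Cc1ccc(OCc2ccccc2)cc1 | intermediate
19 | 4,6-bis[4-(benzyloxy)benzyl]-5-(2-{5-(benzyloxy)-2-[4-(benzyloxy)benzyl]phenyl}ethyl)-1-methoxy-3-(trimethylsilyloxy)cyclohexa-1,3-diene (diastereomer mixture) | COC1=CC(O[Si](C)(C)C)=C(Cc2ccc(OCc3ccccc3)cc2)C(CCc2cc(OCc3ccccc3)ccc2Cc2ccc(OCc3ccccc3)cc2)C1Cc1ccc(OCc2ccccc2)cc1 | intermediate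
20 | {2,4-bis[4-(benzyloxy)benzyl]-3-(2-{5-(benzyloxy)-2-[4-(benzyloxy)benzyl]phenyl}ethyl)-5-methoxyphenoxy}trimethylsilane | COc1cc(O[Si](C)(C)C)c(Cc2ccc(OCc3ccccc3)cc2)c(CCc2cc(OCc3ccccc3)ccc2Cc2ccc(OCc3ccccc3)cc2)c1Cc1ccc(OCc2ccccc2)cc1 | intermediate
21 | 2,4-bis[4-(benzyloxy)benzyl]-3-(2-{5-(benzyloxy)-2-[4-(benzyloxy)benzyl]phenyl}ethyl)-5-methoxyphenol | COc1cc(O)c(Cc2ccc(OCc3ccccc3)cc2)c(CCc2cc(OCc3ccccc3)ccc2Cc2ccc(OCc3ccccc3)cc2)c1Cc1ccc(OCc2ccccc2)cc1 | intermediate
22 | 2,4-bis(4-hydroxybenzyl)-3-{2-[5-hydroxy-2-(4-hydroxybenzyl)phenyl]ethyl}-5-methoxyphenol | COc1cc(O)c(Cc2ccc(O)cc2)c(CCc2cc(O)ccc2Cc2ccc(O)cc2)c1Cc1ccc(O)cc1 | target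

## Step count and risks

Total: 13 steps. Longest linear sequence: 11 steps (1, 2, 3, 4, 5, 7, 9, 10, 11, 12, 13, from compound 1). Steps 6 and 8 are the short side branches.

**Step 9 (key step).** The conjugate addition creates a quaternary carbon next to a tertiary one, so it may be slow and reversible. Retro-Michael cleavage, deconjugation of the enone or Michael-type self-condensation of 12 could then consume material before ring closure. Fallback, from 12 and 13 back to 16: enone 12 is annulated with unsubstituted dimethyl malonate 13 (NaOMe, MeOH, reflux), whose secondary carbanion is much less hindered, to give methyl 5-[4-(benzyloxy)benzyl]-6-(2-{5-(benzyloxy)-2-[4-(benzyloxy)benzyl]phenyl}ethyl)-2,4-dioxocyclohexane-1-carboxylate F1. Its dianion (NaH, then LiN(iPr)2, THF, −78 → 0 °C) should be benzylated by 5 at C1, the site deprotonated last, which gives 16.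

**Step 12.** Once the siloxydiene is consumed, electron transfer or hydride abstraction from the doubly para-oxygenated diarylmethane of the ring B arm, or from the electron-rich product, could lead to over-oxidation. Premature hydrolysis of the silyl dienol ether would return 18. Fallback, from 18 back to 21, without any quinone: the lithium enolate of 18 is trapped with phenylselanyl chloride to give 4,6-bis[4-(benzyloxy)benzyl]-5-(2-{5-(benzyloxy)-2-[4-(benzyloxy)benzyl]phenyl}ethyl)-3-methoxy-6-(phenylselanyl)cyclohex-2-en-1-one F2. Oxidation with H2O2 and pyridine in CH2Cl2 at 0 °C gives the selenoxide F3, whose syn elimination yields a keto tautomer of 21 that enolizes. An exocyclic benzylidene isomer, should it form, would need a separate isomerization to the arene.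

**Step 10.** Demethylation by chloride may be slow for this crowded, enolized substrate. Prolonged heating at 150 °C in the presence of the hydroxide generated could open the ring by retro-Claisen cleavage at the non-enolizable ketone. Fallback, from 12 and 5 back to 17: tert-butyl methyl malonate is benzylated with 5 (NaH, THF/DMF) to give tert-butyl methyl 2-[4-(benzyloxy)benzyl]malonate F4. Annulation with 12 under the conditions of step 9 should close onto the less hindered methyl ester and give tert-butyl 1,5-bis[4-(benzyloxy)benzyl]-6-(2-{5-(benzyloxy)-2-[4-(benzyloxy)benzyl]phenyl}ethyl)-2,4-dioxocyclohexane-1-carboxylate F5. Its ester is cleaved by acid (CF3CO2H, CH2Cl2, 0 °C → rt) with loss of 2-methylpropene, and the β-keto acid decarboxylates to 17.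

**Step 3.** Zinc insertion into the electron-rich benzylic chloride may be accompanied by Wurtz-type homocoupling. Oxidative addition into the electron-rich, ortho-substituted aryl bromide may be slow enough for protodemetalation of 6 to compete. Fallback, from 4 back to 7, with the polarity of the coupling reversed: Miyaura borylation of 4 (bis(pinacolato)diboron, PdCl2(dppf), KOAc, dioxane, 80 °C) gives methyl (E)-3-[5-(benzyloxy)-2-(4,4,5,5-tetramethyl-1,3,2-dioxaborolan-2-yl)phenyl]prop-2-enoate F6. Suzuki–Miyaura coupling of F6 with benzylic chloride 5 (Pd(PPh3)4, K2CO3, dioxane/H2O, 80 °C) gives 7.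

## Further compounds

F1 | step 9 | methyl 5-[4-(benzyloxy)benzyl]-6-(2-{5-(benzyloxy)-2-[4-(benzyloxy)benzyl]phenyl}ethyl)-2,4-dioxocyclohexane-1-carboxylate (diastereomer mixture) | COC(=O)C1C(=O)CC(=O)C(Cc2ccc(OCc3ccccc3)cc2)C1CCc1cc(OCc2ccccc2)ccc1Cc1ccc(OCc2ccccc2)cc1
F2 | step 12 | 4,6-bis[4-(benzyloxy)benzyl]-5-(2-{5-(benzyloxy)-2-[4-(benzyloxy)benzyl]phenyl}ethyl)-3-methoxy-6-(phenylselanyl)cyclohex-2-en-1-one (diastereomer mixture) | COC1=CC(=O)C(Cc2ccc(OCc3ccccc3)cc2)([Se]c2ccccc2)C(CCc2cc(OCc3ccccc3)ccc2Cc2ccc(OCc3ccccc3)cc2)C1Cc1ccc(OCc2ccccc2)cc1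
F3 | step 12 | 4,6-bis[4-(benzyloxy)benzyl]-5-(2-{5-(benzyloxy)-2-[4-(benzyloxy)benzyl]phenyl}ethyl)-3-methoxy-6-(phenylseleninyl)cyclohex-2-en-1-one (diastereomer mixture) | COC1=CC(=O)C(Cc2ccc(OCc3ccccc3)cc2)([Se](=O)c2ccccc2)C(CCc2cc(OCc3ccccc3)ccc2Cc2ccc(OCc3ccccc3)cc2)C1Cc1ccc(OCc2ccccc2)cc1
F4 | step 10 | tert-butyl methyl 2-[4-(benzyloxy)benzyl]malonate (racemic) | COC(=O)C(Cc1ccc(OCc2ccccc2)cc1)C(=O)OC(C)(C)C
F5 | step 10 | tert-butyl 1,5-bis[4-(benzyloxy)benzyl]-6-(2-{5-(benzyloxy)-2-[4-(benzyloxy)benzyl]phenyl}ethyl)-2,4-dioxocyclohexane-1-carboxylate (diastereomer mixture) | CC(C)(C)OC(=O)C1(Cc2ccc(OCc3ccccc3)cc2)C(=O)CC(=O)C(Cc2ccc(OCc3ccccc3)cc2)C1CCc1cc(OCc2ccccc2)ccc1Cc1ccc(OCc2ccccc2)cc1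
F6 | step 3 | methyl (E)-3-[5-(benzyloxy)-2-(4,4,5,5-tetramethyl-1,3,2-dioxaborolan-2-yl)phenyl]prop-2-enoate | COC(=O)/C=C/c1cc(OCc2ccccc2)ccc1B1OC(C)(C)C(C)(C)O1
A1 | alternative 1 | 1-(benzyloxy)-2,4-bis[4-(benzyloxy)benzyl]-3-({5-(benzyloxy)-2-[4-(benzyloxy)benzyl]phenyl}ethynyl)-5-methoxybenzene | COc1cc(OCc2ccccc2)c(Cc2ccc(OCc3ccccc3)cc2)c(C#Cc2cc(OCc3ccccc3)ccc2Cc2ccc(OCc3ccccc3)cc2)c1Cc1ccc(OCc2ccccc2)cc1
A2 | alternative 1 | 1-(benzyloxy)-2,4-bis[4-(benzyloxy)benzyl]-3-iodo-5-methoxybenzene | COc1cc(OCc2ccccc2)c(Cc2ccc(OCc3ccccc3)cc2)c(I)c1Cc1ccc(OCc2ccccc2)cc1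
A3 | alternative 1 | ethynyltrimethylsilane | C#C[Si](C)(C)C
A4 | alternative 1 | 4-(benzyloxy)-1-[4-(benzyloxy)benzyl]-2-bromobenzene | Brc1cc(OCc2ccccc2)ccc1Cc1ccc(OCc2ccccc2)cc1
A5 | alternative 2 | 1-(benzyloxy)-2,4-bis[4-(benzyloxy)benzyl]-3-[(E)-2-{5-(benzyloxy)-2-[4-(benzyloxy)benzyl]phenyl}ethenyl]-5-methoxybenzene | COc1cc(OCc2ccccc2)c(Cc2ccc(OCc3ccccc3)cc2)c(/C=C/c2cc(OCc3ccccc3)ccc2Cc2ccc(OCc3ccccc3)cc2)c1Cc1ccc(OCc2ccccc2)cc1
A6 | alternative 2 | 1-(benzyloxy)-3-iodo-5-methoxybenzene | COc1cc(I)cc(OCc2ccccc2)c1
A7 | alternative 2 | 4-(benzyloxy)-1-[4-(benzyloxy)benzyl]-2-ethenylbenzene | C=Cc1cc(OCc2ccccc2)ccc1Cc1ccc(OCc2ccccc2)cc1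
A8 | alternative 3 | [4-(benzyloxy)phenyl][2-(2-{3-(benzyloxy)-2,6-bis[4-(benzyloxy)benzyl]-5-methoxyphenyl}ethyl)-4-hydroxyphenyl]methanone | COc1cc(OCc2ccccc2)c(Cc2ccc(OCc3ccccc3)cc2)c(CCc2cc(O)ccc2C(=O)c2ccc(OCc3ccccc3)cc2)c1Cc1ccc(OCc2ccccc2)cc1
A9 | alternative 3 | 1-[4-(benzyloxy)phenyl]-5-{3-(benzyloxy)-2,6-bis[4-(benzyloxy)benzyl]-5-methoxyphenyl}pent-2-yn-1-one | COc1cc(OCc2ccccc2)c(Cc2ccc(OCc3ccccc3)cc2)c(CCC#CC(=O)c2ccc(OCc3ccccc3)cc2)c1Cc1ccc(OCc2ccccc2)cc1
A10 | alternative 3 | trans-1-methoxy-3-(trimethylsilyloxy)buta-1,3-diene | CO/C=C/C(=C)O[Si](C)(C)C
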